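**Remark (assumption):** xanthanolide numbering is used (C1–C15 in the hydroxylated half, C1'–C15' in the other). The SMILES is taken literally: the C7/C8/C10 triad is (7R,8R,10S) in one half and (7'S,8'S,10'R) in the other.

## Structural features

- The target is a pseudo-dimer of two xanthanolides. Each half is a cis-fused cyclohepta[b]furan-2-one: ring A with lactone D (C7–C8), and ring B with lactone E (C7'–C8').
- The halves meet in a central cyclohexene, ring C (C1, C2, C3, C11', C13', C5). Ring C is fused to ring A at C1–C5 and spiro-linked to lactone E at the quaternary carbon C11'.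
- Ring A carries C1(OH), C5(C13'), C7(C11), C8(O) and C10(CH3) all on one face. Ring B has the same all-cis C7'/C8'/C10' triad, but in the mirror-image sense.
- C11' sits next to C3 and bonds C3 on the H7' face of lactone E. C1 is a tertiary carbinol trans to H5, so rings A and C are trans-fused.
- Fragile groups: the γ-hydroxy enone (C1–OH, C2=C3, C4=O; base-sensitive), the exocyclic methylene lactone D (Michael acceptor and dienophile), the C1'=C5' alkene and the C4' methyl ketone.
- The real difficulty is twofold: two seven-membered carbocycles with a 1,2,4-triad needed in opposite absolute sense, and the spiro-linked ring C with C11', C5 and C1.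
- Feature the key step exploits: in both halves the ring reads C7(CH2CO)–C8(O)–C9H2–C10(CH3)–C1(carbonyl level)–C5H2–C6H2. This is the one-carbon homologue (extra atom C5 or C5') of a hydrogenated 5-hydroxy-6-methylbenzofuranone. Excising C5/C5' maps rings A/D and B/E onto one flat arene, and both antipodes of its all-cis reduction product are needed.

## Logic of the disconnections

**35 to 31 (C1–O).** The C1–O bond is cut and the C2=C3 alkene is moved back to C1=C2 (35 from 34, from 33, from 32, from 31). The C1 oxygen must stand on the face of ring C that carries C4, so it is best delivered from a C4 hydroxyl. The gain is a target without the γ-hydroxy enone, and with C4' masked. The demand is an epoxidation that picks C1=C2 over C1'=C5' and the C4 face.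

**31 to 27 (C11=C13).** The exocyclic methylene of lactone D is removed (31 from 30, from 27). The diene half then carries no dienophile and cannot self-dimerise. The demand is enolisation at C11 only, which holds because lactone E has no α-hydrogen and both oxygens at C4 and C4' are protected.

**27 to 16 + 26 (C5–C13' and C3–C11').** Ring C is cut at the only place where the two halves meet. This gives two bicyclic pieces of equal size. The demand is control of regiochemistry, the face of the diene, the face of the dienophile and the exo orientation of the lactone carbonyl.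

**16 to 12 + 15; 26 to 23 to 20 + 21.** The C1–C2 bond (and C1'–C2') and the C11'=C13' methylene are cut. Both halves become enol triflates of one bicyclic ketone in its two antipodal forms. The demand is two routine cross-couplings and one lactone methylenation. Boronate 15 comes from 14 and 13.

**12 to 11; 20 to 19.** The C1–O triflate bonds are cut back to the ketones. The demand is kinetic enolisation towards C5 (C5'), away from the methyl-bearing C10 (C10').

**11 to 9; 19 to 17 (key).** C5 (C5') is excised: C1–C5 and C5–C6 are cut and C1–C6 is joined. The seven-membered ring becomes a cyclohexanone in which C7, C8 and C10 are already in place. The demand is insertion on the CH2 side of the ketone only, with no epimerisation at C10.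

**9 and 17 to 8 and 7 to 5 to 4.** The ketone is taken back to the carbinol, the two antipodes to one racemate, and the four sp3 centres to an arene. No enantioselective step is needed, and no antipode is wasted because the target uses both. The demand is all-cis hydrogenation and a clean resolution.

**4 to 1 + 2.** The aryl–CH2 bond and the lactone C–O bond are cut, giving two commercial compounds. The demand is addition para to the quinone methyl.

## Other disconnections considered

**Alternative 1:** the first that comes to mind. Cut C5–C13' and C3–C11' between the fully functionalised monomers, diene A1 (8-epi-xanthatin) and dienophile A2 (the 2,3-dihydro monomer of the mirror-image series). Each would come from its own enantioselective sequence ending in ring-closing enyne metathesis. The forward key step is a thermal Diels–Alder reaction to A3, then a Schenck ene reaction with singlet oxygen and reduction of the hydroperoxide.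
- Two unrelated enantioselective sequences are needed for mirror-image halves, with nothing shared.
- A1 is diene and dienophile at once, so self-dimerisation competes with the cross-reaction.
- Singlet oxygen adds to C1 on the face from which it takes H3. In A3, H3 is cis to H5, whereas the target has the C1 oxygen trans to H5. The C1 epimer is therefore expected.
- The chosen plan keeps a ring C cycloaddition as a late step but is not built around it. It differs in where both seven-membered rings and their mirror-image triads come from, in a diene without a dienophile, and in oxygen delivery from C4.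

**Alternative 2:** cut ring B into vinylcyclopropane A4 and alkyne A5. The forward key step is a (5+2) cycloaddition catalysed by [Rh(CO)2Cl]2, giving cycloheptenone A6 with the C8' carbonyl and the side chain in one step.
- The C10' methyl stands next to the alkyne-derived C1'. To place it, the cyclopropane would have to open at its more substituted bond while the alkyne inserts with its substituted carbon next to that centre. The steric preferences of both elementary steps oppose this.
- C7', C8' and C10' would all have to be set afterwards.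
- There is no common intermediate for the two antipodal series.

**Alternative 3:** cut C5–C13', C11'–C3 and C1–C2. The forward key step is Michael addition of the kinetic enolate of 11 to 26, C-acetylation of the resulting lactone enolate and aldol closure to ketol A7 (a Robinson-type spiroannulation).
- It needs no diene, and the acetyl group arrives on the H7' face as required.
- Aldol closures of this kind favour the cis-fused ketol (OH cis to H5), whereas the target is trans-fused.
- The intermediate lactone enolate can be quenched by proton transfer from the more acidic C5–H.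
- The C3 carbonyl would then have to be turned into the acetyl-bearing alkene through an enol triflate and a carbonylative coupling, which adds at least three steps.

Key step: step 6

## Steps

Step 1
Reactants: 1 2-methyl-1,4-benzoquinone; 2 1,1-diethoxyethene
Product: 4 5-hydroxy-6-methyl-1-benzofuran-2(3H)-one, via 2-ethoxy-6-methyl-1-benzofuran-5-ol 3 (not isolated)
Conditions: 1 added slowly to 2 (1.3 equiv), MeCN, 0 °C to rt; then 2 M HCl, THF, rt
Reagents that add atoms: water, O
Why: Michael-type addition of the electron-rich ketene acetal carbon to C5 of the quinone (β to the carbonyl that is not deactivated by the vinylogous methyl donor, hence para to the methyl), re-aromatisation and ring closure with loss of ethanol give 3; aqueous acid turns this cyclic ketene acetal into the lactone. Known type: addition of ketene acetals to p-quinones; no stereocentre is formed.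

Step 2
Reactants: 4 5-hydroxy-6-methyl-1-benzofuran-2(3H)-one
Product: 5 rac-(3aR*,5R*,6S*,7aR*)-5-hydroxy-6-methylhexahydro-1-benzofuran-2(3H)-one (all-cis)
Conditions: H2 (40 bar), Rh/Al2O3 (5 wt% Rh), EtOAc/AcOH (10:1), 25 °C
Reagents that add atoms: none
Why: Heterogeneous arene hydrogenation delivers all six hydrogens from the catalyst-bound face, so H3a, H5, H6 and H7a become cis; this sets the cis ring fusion and the all-cis C7/C8/C10 relation of both halves in racemic form. Rhodium is chosen because it reduces phenols with little C–O hydrogenolysis.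

Step 3
Reactants: 5 rac-all-cis hydroxy lactone
Product: 6 (3aR,5R,6S,7aR)-6-methyl-2-oxooctahydro-1-benzofuran-5-yl acetate and 7 (3aS,5S,6R,7aS)-5-hydroxy-6-methylhexahydro-1-benzofuran-2(3H)-one, separated by chromatography
Conditions: vinyl acetate (3 equiv), Candida antarctica lipase B (immobilised), MTBE, 30 °C, to 50% conversion
Reagents that add atoms: vinyl acetate, C=COC(C)=O
Why: Lipase-catalysed kinetic resolution by enantioselective transesterification; by the empirical size rule for secondary alcohols the (5R) antipode (large CH(CH3) flank, medium CH2 flank) should be the one acylated. Both antipodes are used (6 for ring A, 7 for ring B), and the carbinol centre that serves as the handle is oxidised away later, so nothing is discarded.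

Step 4
Reactants: 6 (3aR,5R,6S,7aR)-acetate
Product: 8 (3aR,5R,6S,7aR)-5-hydroxy-6-methylhexahydro-1-benzofuran-2(3H)-one
Conditions: Candida antarctica lipase B (immobilised), phosphate buffer pH 7.2/MTBE, 30 °C
Reagents that add atoms: none
Why: Enzymatic ester hydrolysis at neutral pH frees the alcohol without opening the lactone and should raise the optical purity again, since the same antipode is the fast one in hydrolysis.

Step 5
Reactants: 8 (3aR,5R,6S,7aR)-alcohol
Product: 9 (3aR,6S,7aR)-6-methylhexahydro-1-benzofuran-2,5-dione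
Conditions: Dess–Martin periodinane, NaHCO3, CH2Cl2, 0 °C to rt
Reagents that add atoms: none
Why: Dess–Martin oxidation of the secondary alcohol under buffered, non-enolising conditions, so the methyl-bearing α-centre (future C10) keeps the cis configuration set by the hydrogenation.

Step 6
Reactants: 9 (3aR,6S,7aR)-6-methylhexahydro-1-benzofuran-2,5-dione
Product: 11 (3aR,7S,8aR)-7-methylhexahydro-2H-cyclohepta[b]furan-2,6(3H)-dione, via α-silyl ketone 10 (not isolated)
Conditions: TMSCHN2 (1.2 equiv), Sc(OTf)3 (5 mol%), toluene/CH2Cl2, −20 to 0 °C; then 1 M HCl, THF, 0 °C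
Reagents that add atoms: (trimethylsilyl)diazomethane, C[Si](C)(C)C=[N+]=[N-]
Why: Sc(OTf)3 activates the ring ketone of 9, the nucleophilic diazo carbon adds to it, and the β-diazonium alkoxide loses N2 with a 1,2-shift of the α-carbon that lies anti-periplanar to the leaving group. The closest known reaction type is the Lewis-acid-promoted diazoalkane homologation of 2-alkylcycloalkanones (Tiffeneau–Demjanov-type ring expansion with TMSCHN2). No ring is closed; the six-membered carbocycle is enlarged to ring A by a 1,2-alkyl shift that inserts the diazo carbon (future C5) between C1 and C6. The selectivity needed is regiochemical: the CH2 carbon (C6) must migrate and not the methyl-bearing C10; the bulky Me3Si–CH unit adds and rotates away from the α-methyl group, so the less substituted carbon is the one aligned for migration and the carbonyl stays next to C10. No new stereocentre survives, because the silylated carbon of 10 is cleared by protodesilylation. C7 and C8 are spectators, the migrating carbon is a CH2, and C10 is not enolised under the Lewis-acidic low-temperature conditions or the brief cold acid treatment. The lactone carbonyl is far less electrophilic than the scandium-bound ketone and is not attacked. The step turns a hydrogenated arene into the cis-fused cyclohepta[b]furanone with its three stereocentres and a carbonyl at C1, the common handle for the diene of ring A and the side-chain alkene of ring B.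

Step 7
Reactants: 11 (3aR,7S,8aR)-7-methylhexahydro-2H-cyclohepta[b]furan-2,6(3H)-dione
Product: 12 (3aR,7S,8aR)-7-methyl-2-oxo-3,3a,4,7,8,8a-hexahydro-2H-cyclohepta[b]furan-6-yl trifluoromethanesulfonate
Conditions: LiN(iPr)2 (1.05 equiv), THF, −78 °C; then Comins' reagent, −78 to 0 °C
Reagents that add atoms: N-(5-chloropyridin-2-yl)-1,1,1-trifluoro-N-(trifluoromethylsulfonyl)methanesulfonamide (Comins' reagent), FC(F)(F)S(=O)(=O)N(c1ccc(Cl)cn1)S(=O)(=O)C(F)(F)F
Why: Kinetic deprotonation with a bulky lithium amide at −78 °C takes the less substituted α-carbon (C5, a CH2) and not C10 or the less acidic lactone α-position; O-sulfonylation gives the C1=C5 enol triflate and leaves C10 untouched.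

Step 8
Reactants: 13 (S)-but-3-yn-2-ol
Product: 14 (S)-tert-butyl(but-3-yn-2-yloxy)dimethylsilane
Conditions: TBSCl, imidazole, CH2Cl2, 0 °C to rt
Reagents that add atoms: tert-butyldimethylsilyl chloride, CC(C)(C)[Si](C)(C)Cl
Why: Standard silylation of a secondary alcohol; the stereocentre is not touched.

Step 9
Reactants: 14 (S)-tert-butyl(but-3-yn-2-yloxy)dimethylsilane
Product: 15 tert-butyl(dimethyl){[(2S,3E)-4-(4,4,5,5-tetramethyl-1,3,2-dioxaborolan-2-yl)but-3-en-2-yl]oxy}silane
Conditions: pinacolborane (1.1 equiv), Cp2Zr(H)Cl (5 mol%), Et3N (10 mol%), neat, 60 °C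
Reagents that add atoms: pinacolborane, CC1(C)OBOC1(C)C
Why: Zirconium-catalysed syn-hydroboration of the terminal alkyne with pinacolborane gives the (E)-alkenylboronate with boron on the terminal carbon.

Step 10
Reactants: 12 enol triflate of the (3aR,7S,8aR) series; 15 (S,E)-alkenylboronate
Product: 16 (3aR,7S,8aR)-6-[(1E,3S)-3-{[tert-butyl(dimethyl)silyl]oxy}but-1-en-1-yl]-7-methyl-3,3a,4,7,8,8a-hexahydro-2H-cyclohepta[b]furan-2-one
Conditions: Pd(PPh3)4 (5 mol%), K3PO4 (3 M aq), 1,4-dioxane, 60 °C
Reagents that add atoms: none
Why: Suzuki–Miyaura coupling of an alkenyl triflate with an (E)-alkenylboronate forms C1–C2 with retention of both alkene geometries and gives the C5=C1–C2=C3 diene; the lactone should tolerate the short exposure to aqueous phosphate.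

Step 11
Reactants: 7 (3aS,5S,6R,7aS)-alcohol
Product: 17 (3aS,6R,7aS)-6-methylhexahydro-1-benzofuran-2,5-dione
Conditions: Dess–Martin periodinane, NaHCO3, CH2Cl2, 0 °C to rt
Reagents that add atoms: none
Why: As step 5, on the other antipode.

Step 12
Reactants: 17 (3aS,6R,7aS)-6-methylhexahydro-1-benzofuran-2,5-dione
Product: 19 (3aS,7R,8aS)-7-methylhexahydro-2H-cyclohepta[b]furan-2,6(3H)-dione, via α-silyl ketone 18 (not isolated)
Conditions: TMSCHN2 (1.2 equiv), Sc(OTf)3 (5 mol%), toluene/CH2Cl2, −20 to 0 °C; then 1 M HCl, THF, 0 °C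
Reagents that add atoms: (trimethylsilyl)diazomethane, C[Si](C)(C)C=[N+]=[N-]
Why: The ring expansion of step 6 repeated on the mirror-image ketone; the same α-methyl group directs migration of the CH2 carbon, giving ring B with C5' inserted between C1' and C6'.

Step 13
Reactants: 19 (3aS,7R,8aS)-7-methylhexahydro-2H-cyclohepta[b]furan-2,6(3H)-dione
Product: 20 (3aS,7R,8aS)-7-methyl-2-oxo-3,3a,4,7,8,8a-hexahydro-2H-cyclohepta[b]furan-6-yl trifluoromethanesulfonate
Conditions: LiN(iPr)2 (1.05 equiv), THF, −78 °C; then Comins' reagent, −78 to 0 °C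
Reagents that add atoms: N-(5-chloropyridin-2-yl)-1,1,1-trifluoro-N-(trifluoromethylsulfonyl)methanesulfonamide (Comins' reagent), FC(F)(F)S(=O)(=O)N(c1ccc(Cl)cn1)S(=O)(=O)C(F)(F)F
Why: As step 7; kinetic enolisation towards C5' fixes the position of the future C1'=C5' alkene.

Step 14
Reactants: 20 enol triflate of the (3aS,7R,8aS) series; 21 2-methyl-2-vinyl-1,3-dioxolane
Product: 23 (3aS,7R,8aS)-7-methyl-6-[2-(2-methyl-1,3-dioxolan-2-yl)ethyl]-3,3a,4,7,8,8a-hexahydro-2H-cyclohepta[b]furan-2-one, via B-alkyl-9-BBN 22 (not isolated)
Conditions: 21, 9-BBN-H, THF, 0 °C to rt; then 20, Pd(dppf)Cl2 (5 mol%), K3PO4 (3 M aq), DMF, rt to 45 °C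
Reagents that add atoms: none
Why: Anti-Markovnikov hydroboration of the vinyl dioxolane and B-alkyl Suzuki–Miyaura coupling with the alkenyl triflate form C1'–C2' and keep the C1'=C5' alkene in place; the C4' ketone stays masked as the dioxolane.

Step 15
Reactants: 23 dioxolane lactone of the (3aS,7R,8aS) series
Product: 26 (3aS,7R,8aS)-7-methyl-3-methylidene-6-[2-(2-methyl-1,3-dioxolan-2-yl)ethyl]-3,3a,4,7,8,8a-hexahydro-2H-cyclohepta[b]furan-2-one, via Mannich base 24 (not isolated), via ammonium iodide 25 (not isolated)
Conditions: LiN(iPr)2, THF, −78 °C; CH2=NMe2+ I−, −78 °C to rt; then MeI, MeOH, rt; then NaHCO3 (aq), CH2Cl2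
Reagents that add atoms: dimethylmethyleneammonium iodide (Eschenmoser's salt), C=[N+](C)C.[I-]
Why: Lactone α-methylenation by the Mannich route: the lithium enolate is aminomethylated, and quaternisation followed by mild base induces E1cB loss of trimethylamine. C11' is the only acidic site and its configuration is irrelevant because it becomes trigonal.

Step 16
Reactants: 16 silyloxy diene (ring A half); 26 methylene lactone (ring B half)
Product: 27 cycloadduct: ring C cyclohexene (C1=C2) formed by C5–C13' and C3–C11'; H3, H5, H7, H8 and H10 on one face of rings A/C; C3 on the H7' face of lactone E; (S)-CH(OTBS)CH3 at C3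
Conditions: 16 (1.0 equiv), 26 (1.5 equiv), BHT (5 mol%), toluene (1 M), 120 °C, sealed tube
Reagents that add atoms: none
Why: Thermal Diels–Alder reaction in which the diene terminus C5 (larger coefficient through the C1 alkyl substituent) bonds the methylene carbon C13' and C3 bonds C11', the regiochemistry usual for α-methylene lactones with 2-substituted dienes; 16 has no dienophile and 26 no diene, so only the cross-adduct can form. The dienophile should be attacked on the H7' face of the cis-fused lactone (ring B shields the other), with the lactone carbonyl exo as is common for s-cis-locked α-methylene lactones, and the diene should react on the face of the pseudo-axial C10 methyl, anti to the C6–C7 bond and the C7–C9 flap of the chair-like cycloheptene. The (S)-silyloxy centre should reinforce this because its largest group can stand anti to the incoming dienophile, and the E geometry of the diene places H3 cis to H5.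

Step 17
Reactants: 27 cycloadduct
Product: 30 C11-methylidene lactone (silyl ether), via Mannich base 28 (not isolated), via ammonium iodide 29 (not isolated)
Conditions: LiN(iPr)2 (1.3 equiv), THF, −78 °C; CH2=NMe2+ I−, −78 °C to rt; then MeI, MeOH, rt; then NaHCO3 (aq), CH2Cl2
Reagents that add atoms: dimethylmethyleneammonium iodide (Eschenmoser's salt), C=[N+](C)C.[I-]
Why: Same Mannich/elimination methylenation as step 15; C11 of lactone D is the only enolisable position in 27 (the spiro lactone has no α-hydrogen and both O4 and the C4' carbonyl are protected). Doing it after the cycloaddition means the diene never carried a dienophile.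

Step 18
Reactants: 30 methylidene lactone silyl ether
Product: 31 (4S)-C4 alcohol with C1=C2 alkene and methylidene lactone D
Conditions: TBAF/AcOH (1:1), THF, 0 °C to rt
Reagents that add atoms: none
Why: Fluoride cleavage of the silyl ether; acetic acid buffers the alkoxide so that the methylene lactone is not attacked.

Step 19
Reactants: 31 homoallylic alcohol
Product: 32 C1–C2 epoxy alcohol (epoxide oxygen on the face of ring C that carries C4)
Conditions: VO(acac)2 (10 mol%), tBuOOH (1.5 equiv, decane), CH2Cl2, 0 °C to rt
Reagents that add atoms: tert-butyl hydroperoxide, CC(C)(C)OO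
Why: Hydroxyl-directed epoxidation of a homoallylic alcohol: the vanadium alkoxide at O4 delivers the peroxide oxygen to C1=C2 from the face on which C4 stands, which is the face the C1 oxygen needs (cis to C13' and the C10 methyl on ring A). The undirected C1'=C5' alkene should react far more slowly and the electron-poor methylene lactone not at all. The (S) configuration at C4 lets its methyl stand away from C11' in the chair-like transition state.

Step 20
Reactants: 32 epoxy alcohol
Product: 34 C4'-dioxolane of the target (γ-hydroxy enone), via epoxy ketone 33 (not isolated)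
Conditions: Dess–Martin periodinane, NaHCO3, CH2Cl2, 0 °C; then Et3N, rt
Reagents that add atoms: none
Why: Oxidation gives the β,γ-epoxy ketone, in which H3 is α to the new carbonyl; triethylamine removes it and the enolate opens the epoxide at C2 (E1cB), giving the C2=C3 enone and the tertiary C1 alcohol with its configuration unchanged. The temporary C4 stereocentre disappears.

Step 21
Reactants: 34 dioxolane of the target
Product: 35 target CNP0195550.2
Conditions: 1 M HCl/THF (1:4), 0 °C to rt
Reagents that add atoms: water, O
Why: Acid-catalysed hydrolysis of the dioxolane frees the C4' methyl ketone; the tertiary allylic alcohol should not ionise under these mild conditions because the cation would be conjugated with the electron-poor enone.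

## Compound list

1 | 2-methyl-1,4-benzoquinone | CC1=CC(=O)C=CC1=O | starting material
2 | 1,1-diethoxyethene | C=C(OCC)OCC | starting material
3 | 2-ethoxy-6-methyl-1-benzofuran-5-ol | CCOc1cc2cc(O)c(C)cc2o1 | intermediate (not isolated)
4 | 5-hydroxy-6-methyl-1-benzofuran-2(3H)-one | Cc1cc2OC(=O)Cc2cc1O | intermediate
5 | rac-(3aR*,5R*,6S*,7aR*)-5-hydroxy-6-methylhexahydro-1-benzofuran-2(3H)-one (all-cis racemate, both antipodes written) | C1C(=O)O[C@@H]2C[C@H](C)[C@H](O)C[C@H]12.C1C(=O)O[C@H]2C[C@@H](C)[C@@H](O)C[C@@H]12 | intermediate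
6 | (3aR,5R,6S,7aR)-6-methyl-2-oxooctahydro-1-benzofuran-5-yl acetate | C1C(=O)O[C@@H]2C[C@H](C)[C@H](OC(C)=O)C[C@H]12 | intermediate
7 | (3aS,5S,6R,7aS)-5-hydroxy-6-methylhexahydro-1-benzofuran-2(3H)-one | C1C(=O)O[C@H]2C[C@@H](C)[C@@H](O)C[C@@H]12 | intermediate
8 | (3aR,5R,6S,7aR)-5-hydroxy-6-methylhexahydro-1-benzofuran-2(3H)-one | C1C(=O)O[C@@H]2C[C@H](C)[C@H](O)C[C@H]12 | intermediate
9 | (3aR,6S,7aR)-6-methylhexahydro-1-benzofuran-2,5-dione | C1C(=O)O[C@@H]2C[C@H](C)C(=O)C[C@H]12 | intermediate
10 | (3aS,7S,8aR)-7-methyl-5-(trimethylsilyl)hexahydro-2H-cyclohepta[b]furan-2,6(3H)-dione (epimers at C5) | C1C(=O)O[C@@H]2C[C@H](C)C(=O)C([Si](C)(C)C)C[C@H]12 | intermediate (not isolated)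
11 | (3aR,7S,8aR)-7-methylhexahydro-2H-cyclohepta[b]furan-2,6(3H)-dione | C1C(=O)O[C@@H]2C[C@H](C)C(=O)CC[C@H]12 | intermediate
12 | (3aR,7S,8aR)-7-methyl-2-oxo-3,3a,4,7,8,8a-hexahydro-2H-cyclohepta[b]furan-6-yl trifluoromethanesulfonate | C1C(=O)O[C@@H]2C[C@H](C)C(OS(=O)(=O)C(F)(F)F)=CC[C@H]12 | intermediate
13 | (S)-but-3-yn-2-ol | C#C[C@H](C)O | starting material
14 | (S)-tert-butyl(but-3-yn-2-yloxy)dimethylsilane | C#C[C@H](C)O[Si](C)(C)C(C)(C)C | intermediate
15 | tert-butyl(dimethyl){[(2S,3E)-4-(4,4,5,5-tetramethyl-1,3,2-dioxaborolan-2-yl)but-3-en-2-yl]oxy}silane | CC1(C)OB(/C=C/[C@H](C)O[Si](C)(C)C(C)(C)C)OC1(C)C | intermediate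
16 | (3aR,7S,8aR)-6-[(1E,3S)-3-{[tert-butyl(dimethyl)silyl]oxy}but-1-en-1-yl]-7-methyl-3,3a,4,7,8,8a-hexahydro-2H-cyclohepta[b]furan-2-one | C1C(=O)O[C@@H]2C[C@H](C)C(/C=C/[C@H](C)O[Si](C)(C)C(C)(C)C)=CC[C@H]12 | intermediate
17 | (3aS,6R,7aS)-6-methylhexahydro-1-benzofuran-2,5-dione | C1C(=O)O[C@H]2C[C@@H](C)C(=O)C[C@@H]12 | intermediate
18 | (3aR,7R,8aS)-7-methyl-5-(trimethylsilyl)hexahydro-2H-cyclohepta[b]furan-2,6(3H)-dione (epimers at C5) | C1C(=O)O[C@H]2C[C@@H](C)C(=O)C([Si](C)(C)C)C[C@@H]12 | intermediate (not isolated)
19 | (3aS,7R,8aS)-7-methylhexahydro-2H-cyclohepta[b]furan-2,6(3H)-dione | C1C(=O)O[C@H]2C[C@@H](C)C(=O)CC[C@@H]12 | intermediate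
20 | (3aS,7R,8aS)-7-methyl-2-oxo-3,3a,4,7,8,8a-hexahydro-2H-cyclohepta[b]furan-6-yl trifluoromethanesulfonate | C1C(=O)O[C@H]2C[C@@H](C)C(OS(=O)(=O)C(F)(F)F)=CC[C@@H]12 | intermediate
21 | 2-methyl-2-vinyl-1,3-dioxolane | C=CC1(C)OCCO1 | starting material
22 | 9-[2-(2-methyl-1,3-dioxolan-2-yl)ethyl]-9-borabicyclo[3.3.1]nonane | CC1(CCB2C3CCCC2CCC3)OCCO1 | intermediate (not isolated)
23 | (3aS,7R,8aS)-7-methyl-6-[2-(2-methyl-1,3-dioxolan-2-yl)ethyl]-3,3a,4,7,8,8a-hexahydro-2H-cyclohepta[b]furan-2-one | C1C(=O)O[C@H]2C[C@@H](C)C(CCC3(C)OCCO3)=CC[C@@H]12 | intermediate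
24 | 3-[(dimethylamino)methyl] derivative of 23 (epimers at C3 of the lactone) | CN(C)CC1C(=O)O[C@H]2C[C@@H](C)C(CCC3(C)OCCO3)=CC[C@@H]12 | intermediate (not isolated)
25 | trimethylammoniomethyl iodide from 24 | C[N+](C)(C)CC1C(=O)O[C@H]2C[C@@H](C)C(CCC3(C)OCCO3)=CC[C@@H]12.[I-] | intermediate (not isolated)
26 | (3aS,7R,8aS)-7-methyl-3-methylidene-6-[2-(2-methyl-1,3-dioxolan-2-yl)ethyl]-3,3a,4,7,8,8a-hexahydro-2H-cyclohepta[b]furan-2-one | C=C1C(=O)O[C@H]2C[C@@H](C)C(CCC3(C)OCCO3)=CC[C@@H]12 | intermediate
27 | Diels–Alder adduct of 16 and 26 (ring C with C1=C2; saturated lactone D; (S)-CH(OTBS)CH3 at C3; dioxolane at C4'; configuration as in SMILES) | C1C(=O)O[C@@H]2C[C@H](C)C3=C[C@H]([C@H](C)O[Si](C)(C)C(C)(C)C)[C@]4(C[C@@H]3C[C@H]12)C(=O)O[C@H]1C[C@@H](C)C(CCC5(C)OCCO5)=CC[C@H]14 | intermediate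
28 | C11-[(dimethylamino)methyl] derivative of 27 (epimers at C11) | CN(C)CC1C(=O)O[C@@H]2C[C@H](C)C3=C[C@H]([C@H](C)O[Si](C)(C)C(C)(C)C)[C@]4(C[C@@H]3C[C@H]12)C(=O)O[C@H]1C[C@@H](C)C(CCC5(C)OCCO5)=CC[C@H]14 | intermediate (not isolated)
29 | trimethylammoniomethyl iodide from 28 | C[N+](C)(C)CC1C(=O)O[C@@H]2C[C@H](C)C3=C[C@H]([C@H](C)O[Si](C)(C)C(C)(C)C)[C@]4(C[C@@H]3C[C@H]12)C(=O)O[C@H]1C[C@@H](C)C(CCC5(C)OCCO5)=CC[C@H]14.[I-] | intermediate (not isolated)
30 | C11-methylidene lactone, C4 silyl ether | C=C1C(=O)O[C@@H]2C[C@H](C)C3=C[C@H]([C@H](C)O[Si](C)(C)C(C)(C)C)[C@]4(C[C@@H]3C[C@H]12)C(=O)O[C@H]1C[C@@H](C)C(CCC5(C)OCCO5)=CC[C@H]14 | intermediate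
31 | (4S)-C4 alcohol, C1=C2 alkene, methylidene lactone D | C=C1C(=O)O[C@@H]2C[C@H](C)C3=C[C@H]([C@H](C)O)[C@]4(C[C@@H]3C[C@H]12)C(=O)O[C@H]1C[C@@H](C)C(CCC5(C)OCCO5)=CC[C@H]14 | intermediate
32 | C1–C2 epoxy alcohol (epoxide oxygen cis to C4 on ring C) | C=C1C(=O)O[C@@H]2C[C@H](C)[C@@]3(O6)[C@H]6[C@H]([C@H](C)O)[C@]4(C[C@@H]3C[C@H]12)C(=O)O[C@H]1C[C@@H](C)C(CCC5(C)OCCO5)=CC[C@H]14 | intermediate
33 | C1–C2 epoxy C4 ketone | C=C1C(=O)O[C@@H]2C[C@H](C)[C@@]3(O6)[C@H]6[C@H](C(C)=O)[C@]4(C[C@@H]3C[C@H]12)C(=O)O[C@H]1C[C@@H](C)C(CCC5(C)OCCO5)=CC[C@H]14 | intermediate (not isolated)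
34 | C4'-dioxolane of the target | C=C1C(=O)O[C@@H]2C[C@H](C)[C@@]3(O)C=C(C(C)=O)[C@]4(C[C@@H]3C[C@H]12)C(=O)O[C@H]1C[C@@H](C)C(CCC5(C)OCCO5)=CC[C@H]14 | intermediate
35 | CNP0195550.2 | C=C1C(=O)O[C@@H]2C[C@H](C)[C@@]3(O)C=C(C(C)=O)[C@]4(C[C@@H]3C[C@H]12)C(=O)O[C@H]1C[C@@H](C)C(CCC(C)=O)=CC[C@H]14 | target

## Step count and least certain steps

Total step count: 21. Longest linear sequence: 14 steps (steps 1–7, 10, 16–21; the ring B branch through steps 1–3, 11–16 and 17–21 is equally long).

**Step 6 (key step; step 12 repeats it on the antipode).** The likely failure is loss of regiocontrol in the 1,2-shift (migration of the methyl-bearing carbon), or epimerisation at that α-centre during desilylation, or a second homologation of the product ketone. The fallback sets out from 9 and returns at 11. It replaces the diazo insertion by a regiodefined strain-release ring expansion: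
- Kinetic enolisation of 9 with LiN(iPr)2/TMSCl gives the trimethylsilyl enol ether F1 on the CH2 side.
- Cyclopropanation with Et2Zn/CH2I2 gives the siloxycyclopropane F2.
- FeCl3 in DMF opens the internal cyclopropane bond to the β-chloro ketone F3.
- NaOAc in MeOH eliminates to the cycloheptenone F4.
- H2 over Pd/C gives 11.

The same sequence would serve in the mirror-image series between 17 and 19.

**Step 16.** The likely failures are attack on the other face of the diene, insufficient exo preference, or a reaction so slow that the methylene lactone polymerises; the allylic silyloxy centre might also work against the ring bias. The fallback sets out from 12 and returns at 27. It uses the carbonyl-conjugated diene that corresponds to the natural partner, and sets C4 afterwards: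
- Heck reaction of 12 with methyl vinyl ketone (Pd(OAc)2, PPh3, KOAc, DMF) gives the dienone F5.
- Thermal cycloaddition of F5 with 26 gives the ketone adduct F6.
- Reduction with (R)-2-methyl-CBS-oxazaborolidine and catecholborane gives the (4S) alcohol F7.
- TBSCl/imidazole gives 27.

**Step 19.** The likely failures are a slow directed epoxidation at the hindered trisubstituted alkene, with competing oxidation of C1'=C5', or incomplete face control. The fallback sets out from 31 and returns at 34. It places the oxygen by oxidation of an extended enol ether (vinylogous Rubottom oxidation) instead of an epoxide opening: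
- Dess–Martin oxidation of 31 gives the β,γ-unsaturated ketone F8.
- TBSOTf/Et3N gives the silyl dienol ether F9 (C4=C3–C2=C1).
- Dimethyldioxirane at −40 °C attacks the electron-rich diene at C1, and TBAF/AcOH then gives 34.

In this variant the face at C1 would rest on the ring fusion alone.

**Step 3.** The likely failure is low enantioselectivity of the lipase, because both flanks of the carbinol are ring carbons of similar size. The fallback sets out from 5 and returns at 7 and 8. It is a classical resolution through diastereomers: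
- Esterification of 5 with (S)-2-methoxy-2-phenylacetic acid (DCC, DMAP) gives the diastereomeric esters F10 (from the 5R antipode) and F11 (from the 5S antipode).
- These are separated by chromatography or crystallisation.
- Each is cleaved with LiOH and re-lactonised on acidification, F10 giving 8 and F11 giving 7.

## Further compounds

F1 | step 6 | (3aS,6S,7aR)-6-methyl-5-(trimethylsilyloxy)-3a,6,7,7a-tetrahydro-1-benzofuran-2(3H)-one | C1C(=O)O[C@@H]2C[C@H](C)C(O[Si](C)(C)C)=C[C@H]12
F2 | step 6 | siloxycyclopropane from F1 (cyclopropane fused at the former enol ether carbons, configuration there not specified) | C1C(=O)O[C@@H]2C[C@H](C)C3(O[Si](C)(C)C)CC3[C@H]12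
F3 | step 6 | (3aR,7S,8aR)-4-chloro-7-methylhexahydro-2H-cyclohepta[b]furan-2,6(3H)-dione (epimers at C4) | C1C(=O)O[C@@H]2C[C@H](C)C(=O)CC(Cl)[C@H]12
F4 | step 6 | (3aS,7S,8aR)-7-methyl-3,3a,8,8a-tetrahydro-2H-cyclohepta[b]furan-2,6(7H)-dione | C1C(=O)O[C@@H]2C[C@H](C)C(=O)C=C[C@H]12
F5 | step 16 | (3aR,7S,8aR)-7-methyl-6-[(1E)-3-oxobut-1-en-1-yl]-3,3a,4,7,8,8a-hexahydro-2H-cyclohepta[b]furan-2-one | C1C(=O)O[C@@H]2C[C@H](C)C(/C=C/C(C)=O)=CC[C@H]12
F6 | step 16 | Diels–Alder adduct of F5 and 26 (C3 acetyl, C1=C2 alkene) | C1C(=O)O[C@@H]2C[C@H](C)C3=C[C@H](C(C)=O)[C@]4(C[C@@H]3C[C@H]12)C(=O)O[C@H]1C[C@@H](C)C(CCC5(C)OCCO5)=CC[C@H]14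
F7 | step 16 | (4S) alcohol from F6 | C1C(=O)O[C@@H]2C[C@H](C)C3=C[C@H]([C@H](C)O)[C@]4(C[C@@H]3C[C@H]12)C(=O)O[C@H]1C[C@@H](C)C(CCC5(C)OCCO5)=CC[C@H]14
F8 | step 19 | C4 ketone from 31 (C1=C2 alkene, methylidene lactone D) | C=C1C(=O)O[C@@H]2C[C@H](C)C3=C[C@H](C(C)=O)[C@]4(C[C@@H]3C[C@H]12)C(=O)O[C@H]1C[C@@H](C)C(CCC5(C)OCCO5)=CC[C@H]14
F9 | step 19 | tert-butyldimethylsilyl dienol ether of F8 (C4=C3–C2=C1, enol ether geometry not specified) | C=C1C(=O)O[C@@H]2C[C@H](C)C3=CC(=C(C)O[Si](C)(C)C(C)(C)C)[C@]4(C[C@@H]3C[C@H]12)C(=O)O[C@H]1C[C@@H](C)C(CCC5(C)OCCO5)=CC[C@H]14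
F10 | step 3 | (3aR,5R,6S,7aR)-6-methyl-2-oxooctahydro-1-benzofuran-5-yl (2S)-2-methoxy-2-phenylacetate | C1C(=O)O[C@@H]2C[C@H](C)[C@H](OC(=O)[C@@H](OC)c3ccccc3)C[C@H]12
F11 | step 3 | (3aS,5S,6R,7aS)-6-methyl-2-oxooctahydro-1-benzofuran-5-yl (2S)-2-methoxy-2-phenylacetate | C1C(=O)O[C@H]2C[C@@H](C)[C@@H](OC(=O)[C@@H](OC)c3ccccc3)C[C@@H]12
A1 | alternative 1 | 8-epi-xanthatin, (3aR,7S,8aR)-7-methyl-3-methylidene-6-[(1E)-3-oxobut-1-en-1-yl]-3,3a,4,7,8,8a-hexahydro-2H-cyclohepta[b]furan-2-one | C=C1C(=O)O[C@@H]2C[C@H](C)C(/C=C/C(C)=O)=CC[C@H]12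
A2 | alternative 1 | (3aS,7R,8aS)-7-methyl-3-methylidene-6-(3-oxobutyl)-3,3a,4,7,8,8a-hexahydro-2H-cyclohepta[b]furan-2-one | C=C1C(=O)O[C@H]2C[C@@H](C)C(CCC(C)=O)=CC[C@@H]12
A3 | alternative 1 | Diels–Alder adduct of A1 and A2 (1-deoxy precursor with C1=C2 alkene) | C=C1C(=O)O[C@@H]2C[C@H](C)C3=C[C@H](C(C)=O)[C@]4(C[C@@H]3C[C@H]12)C(=O)O[C@H]1C[C@@H](C)C(CCC(C)=O)=CC[C@H]14
A4 | alternative 2 | tert-butyl(dimethyl)[(1-vinylcyclopropyl)oxy]silane | C=CC1(O[Si](C)(C)C(C)(C)C)CC1
A5 | alternative 2 | hex-5-yn-2-one | CC(=O)CCC#C
A6 | alternative 2 | 4-(3-oxobutyl)cyclohept-4-en-1-one | CC(=O)CCC1=CCCC(=O)CC1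
A7 | alternative 3 | ring C ketol (C1 carbinol, C3 ketone) from 11 and 26, drawn with the C1 configuration the target needs | C1C(=O)O[C@@H]2C[C@H](C)[C@@]3(O)CC(=O)[C@]4(C[C@@H]3C[C@H]12)C(=O)O[C@H]1C[C@@H](C)C(CCC5(C)OCCO5)=CC[C@H]14
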